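**Plan** (longipinane locants: C1 = ketone, C2=C3(CH3) = enone alkene, C4–C5–C11–C10 = cyclobutane with CH3 on C10, C6 = C(CH3)2, C7 = senecioate carbon, C8 = CH2, C9 = tiglate carbon)
1. Retrosynthetic cuts, in order: the two ester C–O bonds; C7–C8 (aldol condensation; C8 comes from MeLi added to a nitrile C9); the cyclobutane bond C4–C10; C5–C6 ([3,3] shift). What remains is the cyclohexene of (1S,4R)-p-mentha-2,8-dien-1-ol plus an isobutyrate.
2. Forward ring order: the six-membered ring is bought; the four-membered ring is closed next (bicyclo[3.1.1]heptane); the seven-membered ring is closed third, across cyclobutane carbons C5 and C10; the C1 ketone and the two esters come last.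
3. Enabling feature: C10 is a quaternary cyclobutane carbon whose substituent C9 can be a nitrile, and C4 lies next to C3, the methyl-bearing carbon that ends as the enone β-carbon. A C3–C4 epoxide on a cyclohexane whose C11 side chain carries the nitrile anion lets C10 attack C4 across the ring (1,3); the oxirane strain pays for the cyclobutane, and the oxygen left on C3 becomes the C2=C3 alkene.
4. Stereochemistry: C11 from the chiral pool; C5 by suprafacial Ireland–Claisen transfer; C4 (inversion) and C10 (cyano anti to the C1–C3 bridge) in the ring closure; C7 by ligand-controlled conjugate borylation; C9 by 1,3-anti Evans–Tishchenko hydride delivery.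

Key step: step 7

Remark: alcohol 1 is taken as an article of commerce (made from (R)-limonene); compounds 9–13 are carried as both epimers at the CH(CH3) carbon (future C10), which converge in step 7.

**Step 1**
Reactants: 1 (1S,4R)-1-methyl-4-(prop-1-en-2-yl)cyclohex-2-en-1-ol; 2 2-methylpropanoyl chloride
Product: 3 (1S,4R)-1-methyl-4-(prop-1-en-2-yl)cyclohex-2-en-1-yl 2-methylpropanoate
Conditions: n-BuLi, THF, −78 °C; then 2, −78 → 0 °C
Reagents that add atoms: none
Why: O-acylation of the lithium alkoxide of a tertiary allylic alcohol with an acid chloride should give the ester without touching a stereocentre.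

**Step 2**
Reactants: 3 the isobutyrate
Product: 6 2-methyl-2-[(1S,6R)-3-methyl-6-(prop-1-en-2-yl)cyclohex-2-en-1-yl]propan-1-ol, via silyl ketene acetal 4 (not isolated), via trimethylsilyl ester 5 (not isolated)
Conditions: LiN(i-Pr)2, Me3SiCl–Et3N, THF, −78 → 60 °C; then LiAlH4, 0 °C; aq. NaOH work-up
Reagents that add atoms: none
Why: Ireland–Claisen rearrangement: the suprafacial [3,3] shift should place the new C5–C6 bond on the ring face that carried the ester oxygen, i.e. cis to the isopropenyl group (sets C5), and create the C3=C4 alkene; LiAlH4 then reduces the silyl ester in the same pot.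

**Step 3**
Reactants: 6 the neopentyl alcohol
Product: 7 triethylsilyl ether of 6
Conditions: Et3SiCl, imidazole, CH2Cl2, 0 °C → rt
Reagents that add atoms: chlorotriethylsilane CC[Si](Cl)(CC)CC
Why: Silylation of the primary alcohol masks an oxygen that would otherwise open the later epoxide by 5-exo attack.

**Step 4**
Reactants: 7 the silyl ether
Product: 9 2-{cis-4-methyl-2-[2-methyl-1-(triethylsilyloxy)propan-2-yl]cyclohex-3-en-1-yl}propan-1-ol (both epimers at the CH(CH3) carbon), via B-alkyl-9-borabicyclononane 8 (not isolated)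
Conditions: 9-BBN, THF, 0 °C → rt; then NaOH, H2O2, 0 °C
Reagents that add atoms: hydrogen peroxide OO
Why: Hydroboration–oxidation: 9-BBN should select the 1,1-disubstituted exocyclic alkene over the hindered trisubstituted ring alkene and place oxygen on the terminal carbon (future C9); the new CH(CH3) centre is later erased by deprotonation.

**Step 5**
Reactants: 9 the primary alcohol
Product: 11 2-{cis-4-methyl-2-[2-methyl-1-(triethylsilyloxy)propan-2-yl]cyclohex-3-en-1-yl}propanenitrile, via aldehyde 10 (not isolated)
Conditions: TEMPO (cat.), PhI(OAc)2, NH4OAc, MeCN–H2O, rt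
Reagents that add atoms: ammonium acetate CC(=O)[O-].[NH4+]
Why: Nitroxyl-catalysed oxidation to the aldehyde, imine formation with ammonia and further oxidation of the aldimine should give the nitrile in one pot without affecting the alkene.

**Step 6**
Reactants: 11 the alkenyl nitrile
Product: 12 3,4-epoxide of 11 with the oxygen trans to both ring side chains
Conditions: mCPBA, NaHCO3, CH2Cl2, 0 °C
Reagents that add atoms: 3-chloroperoxybenzoic acid OOC(=O)c1cccc(Cl)c1
Why: Prilezhaev epoxidation: the peracid should approach the trisubstituted alkene from the face opposite the two cis side chains (the allylic quaternary group on C5 blocks the other face), which fixes the oxygen on C3 and C4.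

**Step 7**
Reactants: 12 the epoxy nitrile
Product: 14 2-hydroxy-2,6-dimethyl-7-[2-methyl-1-(triethylsilyloxy)propan-2-yl]bicyclo[3.1.1]heptane-6-carbonitrile (cyano and the C7 side chain both anti to the three-carbon bridge), via potassium nitrile anion 13 (not isolated)
Conditions: KN(SiMe3)2, toluene, −78 → 60 °C; aq. NH4Cl
Reagents that add atoms: none
Why: KN(SiMe3)2 removes the proton alpha to the nitrile (both epimers give the same planar anion 13), which sits on C11 cis-1,3 to C4 and attacks C4 from the face opposite the epoxide oxygen in an intramolecular SN2 opening; the closest known reaction type is the Stork epoxynitrile cyclisation, which forms cyclobutanes in preference to cyclopentanes. The ring C4–C5–C11–C10 closes in the 4-exo-tet mode (the breaking C4–O bond lies outside the new ring) and turns the cyclohexane into the bicyclo[3.1.1]heptane. C4 is set by inversion (the epoxide face was fixed in step 6) and C3 keeps its oxygen; at C10 the small linear cyano group should take the position anti to the C1–C3 bridge, next to the bulky C5 substituent, with methyl toward the bridge, because the alternative presses methyl against the quaternary C6 group. The selectivity needed is attack at C4 rather than at the methyl-bearing C3 (which would give a bicyclo[2.2.1]heptane by 5-exo closure through C1–C2); it is secured because C3 is a fully substituted epoxide carbon that resists SN2 attack with a potassium counter-ion in a non-polar solvent, whereas C4 is secondary and trans-diaxial to the leaving oxygen. The alkoxide left on C3 is the handle for the enone alkene.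

**Step 8**
Reactants: 14 the tertiary alcohol
Product: 16 2,6-dimethyl-7-[2-methyl-1-(triethylsilyloxy)propan-2-yl]bicyclo[3.1.1]hept-2-ene-6-carbonitrile, via sulfamate ester 15 (not isolated)
Conditions: Burgess reagent (methyl N-(triethylammoniosulfonyl)carbamate), toluene, 60 °C
Reagents that add atoms: none
Why: Burgess dehydration (syn elimination through the sulfamate): C4 is a bridgehead, so only H-2 or a methyl hydrogen can leave, and the more substituted endocyclic C2=C3 alkene is expected to predominate under neutral conditions that avoid a free pinanyl-type cation.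

**Step 9**
Reactants: 16 the bicyclic nitrile
Product: 18 1-[7-(1-hydroxy-2-methylpropan-2-yl)-2,6-dimethylbicyclo[3.1.1]hept-2-en-6-yl]ethan-1-one, via N-lithio ketimine 17 (not isolated)
Conditions: MeLi, Et2O, 0 °C → rt; then AcOH–THF–H2O, 40 °C
Reagents that add atoms: methyllithium [Li]C; water O
Why: Organolithium addition to the nitrile (no alpha hydrogen) should stop at the lithio ketimine, and mild aqueous acid should hydrolyse it to the methyl ketone (C8 introduced) while cleaving the triethylsilyl ether.

**Step 10**
Reactants: 18 the hydroxy ketone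
Product: 19 2-(6-acetyl-2,6-dimethylbicyclo[3.1.1]hept-2-en-7-yl)-2-methylpropanal
Conditions: Dess–Martin periodinane, NaHCO3, CH2Cl2, rt
Reagents that add atoms: none
Why: Dess–Martin oxidation should convert the neopentyl primary alcohol into the non-enolisable aldehyde (C7) without touching the strained alkene.

**Step 11**
Reactants: 19 the keto aldehyde
Product: 21 longipina-2,7-dien-9-one, via aldol adduct 20 (not isolated)
Conditions: NaOMe, MeOH, 0 → 50 °C
Reagents that add atoms: none
Why: Intramolecular aldol condensation: the methyl ketone (C8, the only enolisable site) should add to the aldehyde held next to it on the same face of the cyclobutane, and E1cB loss of water closes the seven-membered ring as the cis enone without creating a stereocentre.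

**Step 12**
Reactants: 21 the tricyclic dienone
Product: 22 longipina-2,7-diene-1,9-dione
Conditions: CrO3, 3,5-dimethylpyrazole, CH2Cl2, −20 °C
Reagents that add atoms: chromium trioxide O=[Cr](=O)=O
Why: Allylic oxidation of the ring methylene C1 next to the trisubstituted alkene (the α-pinene to verbenone type of oxidation) should give the enone; the cycloheptenone has no allylic hydrogens because C6 and C10 are quaternary.

**Step 13**
Reactants: 22 the dienedione
Product: 24 (7R)-7-hydroxylongipin-2-ene-1,9-dione, via pinacol boronate 23 (not isolated)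
Conditions: CuCl (5 mol %), NaOt-Bu (10 mol %), Josiphos-type ligand 1-[2-(diphenylphosphino)ferrocenyl]ethyldicyclohexylphosphine (enantiomer that gives 7R), B2pin2, MeOH, THF, rt; then NaBO3·4H2O, THF–H2O
Reagents that add atoms: sodium perborate [Na+].[Na+].O[B-]1(O)OO[B-](O)(O)OO1
Why: Copper-catalysed asymmetric conjugate borylation should add boron to C7 of the less substituted enone much faster than to the β,β-disubstituted bicyclic enone, with the chiral ligand rather than the nearly symmetric surroundings choosing the face; oxidation of the C–B bond goes with retention.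

**Step 14**
Reactants: 24 the β-hydroxy ketone; 25 3-methylbut-2-enal
Product: 26 (7R,9R)-9-hydroxy-1-oxolongipin-2-en-7-yl 3-methylbut-2-enoate
Conditions: 25 (6 equiv), SmI2 (30 mol %), THF, −10 °C
Reagents that add atoms: none
Why: Evans–Tishchenko reduction: the samarium-bound hemiacetal formed from the C7 hydroxyl and the aldehyde should deliver hydride intramolecularly to the C9 ketone, giving the 1,3-anti (trans) C9 alcohol and leaving C7 as its senecioate in one operation.

**Step 15**
Reactants: 26 the hydroxy senecioate; 27 (E)-2-methylbut-2-enoyl chloride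
Product: 28 target CNP0277258.1, (7R,9R)-7-(3-methylbut-2-enoyloxy)-9-[(E)-2-methylbut-2-enoyloxy]longipin-2-en-1-one
Conditions: pyridine, DMAP (cat.), CH2Cl2, 0 °C → rt
Reagents that add atoms: none
Why: DMAP-catalysed acylation of the remaining hindered secondary alcohol with the acid chloride should give the tiglate with the E geometry of the reagent retained.

**Compound list**
1 | (1S,4R)-1-methyl-4-(prop-1-en-2-yl)cyclohex-2-en-1-ol (hydroxyl cis to isopropenyl) | C[C@@]1(O)C=C[C@H](C(C)=C)CC1 | starting material
2 | 2-methylpropanoyl chloride | CC(C)C(Cl)=O | starting material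
3 | (1S,4R)-1-methyl-4-(prop-1-en-2-yl)cyclohex-2-en-1-yl 2-methylpropanoate | C[C@@]1(OC(=O)C(C)C)C=C[C@H](C(C)=C)CC1 | intermediate
4 | trimethylsilyl ketene acetal of 3 (formed in the flask) | C[C@@]1(OC(O[Si](C)(C)C)=C(C)C)C=C[C@H](C(C)=C)CC1 | intermediate
5 | trimethylsilyl 2-methyl-2-[(1S,6R)-3-methyl-6-(prop-1-en-2-yl)cyclohex-2-en-1-yl]propanoate (formed in the flask) | C[Si](C)(C)OC(=O)C(C)(C)[C@H]1C=C(C)CC[C@H]1C(C)=C | intermediate
6 | 2-methyl-2-[(1S,6R)-3-methyl-6-(prop-1-en-2-yl)cyclohex-2-en-1-yl]propan-1-ol (ring substituents cis) | OCC(C)(C)[C@H]1C=C(C)CC[C@H]1C(C)=C | intermediate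
7 | triethylsilyl ether of 6 | CC[Si](CC)(CC)OCC(C)(C)[C@H]1C=C(C)CC[C@H]1C(C)=C | intermediate
8 | B-alkyl-9-borabicyclo[3.3.1]nonane from 7, boron on the terminal carbon of the former isopropenyl group (formed in the flask) | CC[Si](CC)(CC)OCC(C)(C)[C@H]1C=C(C)CC[C@H]1C(C)CB1C2CCCC1CCC2 | intermediate
9 | 2-{cis-4-methyl-2-[2-methyl-1-(triethylsilyloxy)propan-2-yl]cyclohex-3-en-1-yl}propan-1-ol (both epimers at the CH(CH3) carbon) | CC[Si](CC)(CC)OCC(C)(C)[C@H]1C=C(C)CC[C@H]1C(C)CO | intermediate
10 | 2-{cis-4-methyl-2-[2-methyl-1-(triethylsilyloxy)propan-2-yl]cyclohex-3-en-1-yl}propanal (formed in the flask) | CC[Si](CC)(CC)OCC(C)(C)[C@H]1C=C(C)CC[C@H]1C(C)C=O | intermediate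
11 | 2-{cis-4-methyl-2-[2-methyl-1-(triethylsilyloxy)propan-2-yl]cyclohex-3-en-1-yl}propanenitrile (both epimers) | CC[Si](CC)(CC)OCC(C)(C)[C@H]1C=C(C)CC[C@H]1C(C)C#N | intermediate
12 | 3,4-epoxide of 11, oxygen trans to both ring side chains | CC[Si](CC)(CC)OCC(C)(C)[C@H]1[C@@H]2O[C@]2(C)CC[C@H]1C(C)C#N | intermediate
13 | potassium salt of the α-cyano carbanion of 12 (formed in the flask) | CC[Si](CC)(CC)OCC(C)(C)[C@H]1[C@@H]2O[C@]2(C)CC[C@H]1[C-](C)C#N.[K+] | intermediate
14 | 2-hydroxy-2,6-dimethyl-7-[2-methyl-1-(triethylsilyloxy)propan-2-yl]bicyclo[3.1.1]heptane-6-carbonitrile (cyano and C7 side chain anti to the three-carbon bridge; hydroxyl on the C7 side of that bridge) | CC[Si](CC)(CC)OCC(C)(C)[C@@H]1[C@H]2CC[C@@](C)(O)[C@@H]1[C@@]2(C)C#N | intermediate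
15 | triethylammonium N-(methoxycarbonyl)sulfamate ester of 14 (formed in the flask) | CC[Si](CC)(CC)OCC(C)(C)[C@@H]1[C@H]2CC[C@@](C)(OS(=O)(=O)[N-]C(=O)OC)[C@@H]1[C@@]2(C)C#N.CC[NH+](CC)CC | intermediate
16 | 2,6-dimethyl-7-[2-methyl-1-(triethylsilyloxy)propan-2-yl]bicyclo[3.1.1]hept-2-ene-6-carbonitrile | CC[Si](CC)(CC)OCC(C)(C)[C@@H]1[C@H]2CC=C(C)[C@@H]1[C@@]2(C)C#N | intermediate
17 | N-lithio ketimine from 16 and MeLi (formed in the flask) | CC[Si](CC)(CC)OCC(C)(C)[C@@H]1[C@H]2CC=C(C)[C@@H]1[C@@]2(C)C(C)=N[Li] | intermediate
18 | 1-[7-(1-hydroxy-2-methylpropan-2-yl)-2,6-dimethylbicyclo[3.1.1]hept-2-en-6-yl]ethan-1-one | OCC(C)(C)[C@@H]1[C@H]2CC=C(C)[C@@H]1[C@@]2(C)C(C)=O | intermediate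
19 | 2-(6-acetyl-2,6-dimethylbicyclo[3.1.1]hept-2-en-7-yl)-2-methylpropanal | O=CC(C)(C)[C@@H]1[C@H]2CC=C(C)[C@@H]1[C@@]2(C)C(C)=O | intermediate
20 | 7-hydroxylongipin-2-en-9-one, both C7 epimers (formed in the flask) | O=C1CC(O)C(C)(C)[C@@H]2[C@H]3CC=C(C)[C@@H]2[C@]31C | intermediate
21 | longipina-2,7-dien-9-one | O=C1C=CC(C)(C)[C@@H]2[C@H]3CC=C(C)[C@@H]2[C@]31C | intermediate
22 | longipina-2,7-diene-1,9-dione | O=C1C=CC(C)(C)[C@@H]2[C@H]3C(=O)C=C(C)[C@@H]2[C@]31C | intermediate
23 | (7R)-7-(4,4,5,5-tetramethyl-1,3,2-dioxaborolan-2-yl)longipin-2-ene-1,9-dione (formed in the flask) | O=C1C[C@@H](B4OC(C)(C)C(C)(C)O4)C(C)(C)[C@@H]2[C@H]3C(=O)C=C(C)[C@@H]2[C@]31C | intermediate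
24 | (7R)-7-hydroxylongipin-2-ene-1,9-dione | O=C1C[C@@H](O)C(C)(C)[C@@H]2[C@H]3C(=O)C=C(C)[C@@H]2[C@]31C | intermediate
25 | 3-methylbut-2-enal | CC(C)=CC=O | starting material
26 | (7R,9R)-9-hydroxy-1-oxolongipin-2-en-7-yl 3-methylbut-2-enoate | O[C@@H]1C[C@@H](OC(=O)C=C(C)C)C(C)(C)[C@@H]2[C@H]3C(=O)C=C(C)[C@@H]2[C@]31C | intermediate
27 | (E)-2-methylbut-2-enoyl chloride | C/C=C(\C)C(Cl)=O | starting material
28 | CNP0277258.1, (7R,9R)-7-(3-methylbut-2-enoyloxy)-9-[(E)-2-methylbut-2-enoyloxy]longipin-2-en-1-one | C/C=C(\C)C(=O)O[C@@H]1C[C@@H](OC(=O)C=C(C)C)C(C)(C)[C@@H]2[C@H]3C(=O)C=C(C)[C@@H]2[C@]31C | target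

**Totals and risks**
Total step count: 15. Longest linear sequence: 15 steps (1 to 28).

Step 7 is the most exposed. The amide base may isomerise the epoxide to an allylic alcohol, or the hindered tertiary carbanion may fail to reach C4. The fallback sets out from 11. Catalytic OsO4 with N-methylmorpholine N-oxide should dihydroxylate the ring alkene on the face away from the two side chains to give the cis-diol F1. Methanesulfonyl chloride in pyridine should sulfonylate only the secondary C4 hydroxyl to give the hydroxy mesylate F2; its cis tertiary hydroxyl cannot re-form an epoxide. KN(SiMe3)2 in toluene should then displace the mesylate by the nitrile anion with inversion, the classical sulfonate alkylation route to bicyclo[3.1.1]heptanes, and the route is rejoined at 14.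

Step 8 may suffer ionisation of the tertiary sulfamate with a Wagner–Meerwein shift of a cyclobutane bond, or loss of a methyl hydrogen in place of H-2. The fallback sets out from 14. SOCl2 in pyridine at −30 °C would eliminate from the chlorosulfite without a free cation. The exocyclic methylene isomer F3 formed beside 16 would not be separated but isomerised with catalytic RhCl3·3H2O in ethanol to the more stable endocyclic trisubstituted alkene, so the route is rejoined at 16.

Step 14 may fail because the conjugated aldehyde forms the hemiacetal and transfers hydride too slowly, or because SmI2 attacks the enone or promotes acyl migration. The fallback sets out from 24. The Evans–Tishchenko reduction with acetaldehyde, its standard partner, should give the anti hydroxy acetate F4. Acylation of the C9 hydroxyl with 27 (pyridine, DMAP) would give the acetate tiglate F5. K2CO3 in methanol at 0 °C should cleave the acetate much faster than the conjugated, α-branched tiglate to give the C7 alcohol F6. Esterification with 3-methylbut-2-enoic acid (2,4,6-trichlorobenzoyl chloride, Et3N, DMAP) then gives the target, so the route is rejoined at 28.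

**Further compounds**
F1 | step 7 | cis-3,4-diol of 11, both hydroxyls trans to the ring side chains | CC[Si](CC)(CC)OCC(C)(C)[C@H]1[C@H](O)[C@](C)(O)CC[C@H]1C(C)C#N
F2 | step 7 | secondary C4 methanesulfonate of F1 | CC[Si](CC)(CC)OCC(C)(C)[C@H]1[C@H](OS(C)(=O)=O)[C@](C)(O)CC[C@H]1C(C)C#N
F3 | step 8 | 6-methyl-2-methylidene-7-[2-methyl-1-(triethylsilyloxy)propan-2-yl]bicyclo[3.1.1]heptane-6-carbonitrile | CC[Si](CC)(CC)OCC(C)(C)[C@@H]1[C@H]2CCC(=C)[C@@H]1[C@@]2(C)C#N
F4 | step 14 | (7R,9R)-9-hydroxy-1-oxolongipin-2-en-7-yl acetate | O[C@@H]1C[C@@H](OC(C)=O)C(C)(C)[C@@H]2[C@H]3C(=O)C=C(C)[C@@H]2[C@]31C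
F5 | step 14 | (7R,9R)-7-acetoxy-1-oxolongipin-2-en-9-yl (E)-2-methylbut-2-enoate | C/C=C(\C)C(=O)O[C@@H]1C[C@@H](OC(C)=O)C(C)(C)[C@@H]2[C@H]3C(=O)C=C(C)[C@@H]2[C@]31C
F6 | step 14 | (7R,9R)-7-hydroxy-1-oxolongipin-2-en-9-yl (E)-2-methylbut-2-enoate | C/C=C(\C)C(=O)O[C@@H]1C[C@@H](O)C(C)(C)[C@@H]2[C@H]3C(=O)C=C(C)[C@@H]2[C@]31C
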